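Remark: the descriptor at the carbinol carbon of the given SMILES corresponds to (S). (11Z)-Hexadec-11-en-1-ol and N-methoxy-N-methyl-3-oxobutanamide are taken as purchasable. Atoms are numbered as in the chromen-4-one target (O1, C2, C3, C4, C4a, C5 to C8, C8a) throughout.

**Retrosynthetic overview**
Ring A is the γ-pyranone (O1, C2, C3, C4, C4a, C8a); ring B is the carbocycle (C4a, C5, C6, C7, C8, C8a).
Last disconnections, done in one flask: C5–OH ⇒ C5=O (asymmetric transfer hydrogenation) and C7–C8 ⇒ a monocyclic 3-acryloyl-2-methyl-γ-pyranone (intramolecular vinylogous Michael addition).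
Enabling feature: C8 sits on C8a of ring A and is γ to the ring carbonyl C4=O through C8a=C4a, so it is a latent carbanion; the carbinol carbon C5 sits on the neighbouring ring atom C4a, and at the ketone level C5/C6/C7 is an enone whose β-carbon C7 lies one six-membered ring away from C8.
Acryloyl pyranone ⇒ pyranone Weinreb amide + vinylmagnesium bromide; ring A ⇒ acylketene (from a γ-alkylated tert-butyl acetoacetate) + N-methoxy-N-methylacetoacetamide, which fixes the C8 methyl on C8a and the C5 carbonyl on C4a.
Side chain ⇒ acetoacetate dianion + (Z)-1-iodohexadec-11-ene from the pheromone alcohol, with the Z-alkene bought in; ring A is formed first (step 3), ring B last (step 5).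

Key step: step 5

**Route**

Step 1
Reactants: 1 (11Z)-hexadec-11-en-1-ol
Product: 2 (11Z)-1-iodohexadec-11-ene
Conditions: PPh3, I2, imidazole, CH2Cl2, 0 °C → rt
Reagents that add atoms: iodine, [I][I]
Why: Appel-type iodination; the primary oxyphosphonium is displaced by iodide in an SN2 step that leaves the isolated Z-alkene untouched.

Step 2
Reactants: 2 (11Z)-1-iodohexadec-11-ene; 3 tert-butyl acetoacetate (tert-butyl 3-oxobutanoate)
Product: 4 tert-butyl (15Z)-3-oxoicos-15-enoate
Conditions: 3, NaH, THF, 0 °C; n-BuLi, 0 °C; then 2, 0 °C → rt; cold 1 M HCl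
Reagents that add atoms: none
Why: Weiler dianion alkylation; the terminal carbanion of the acetoacetate dianion is the most nucleophilic site and should be alkylated cleanly by the primary iodide, giving the four carbons that become C4, C3, C2 and the first side-chain CH2.

Step 3
Reactants: 4 tert-butyl (15Z)-3-oxoicos-15-enoate; 5 N-methoxy-N-methyl-3-oxobutanamide
Product: 8 6-[(12Z)-heptadec-12-en-1-yl]-N-methoxy-N,2-dimethyl-4-oxo-4H-pyran-3-carboxamide, via acylketene 6 (not isolated), via triketo amide 7 (not isolated)
Conditions: 5 (3 equiv), DMAP (0.2 equiv), toluene, 110 °C, slow addition of 4, 4 Å sieves in the reflux return; then p-TsOH·H2O (0.1 equiv), 80 °C, Dean–Stark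
Reagents that add atoms: none
Why: thermal loss of tert-butanol from the β-keto ester gives acylketene 6, which should acylate the central carbon of the enolised β-keto amide (acylketene C-acylation of a β-dicarbonyl compound, with DMAP moving any O-acyl product to carbon) to give 7, and acid-catalysed cyclodehydration between its two 1,5-related ketones closes ring A in the only 4-pyranone sense available, with the methyl on C8a and the amide on C4a.

Step 4
Reactants: 8 6-[(12Z)-heptadec-12-en-1-yl]-N-methoxy-N,2-dimethyl-4-oxo-4H-pyran-3-carboxamide; 9 vinylmagnesium bromide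
Product: 10 6-[(12Z)-heptadec-12-en-1-yl]-2-methyl-3-(prop-2-enoyl)-4H-pyran-4-one
Conditions: 9 (2.5 equiv), THF, −78 → −20 °C; inverse quench into cold 1 M HCl; crude enone used at once
Reagents that add atoms: none
Why: Weinreb ketone synthesis; the chelated tetrahedral magnesium adduct should stop at mono-addition and collapse to the enone only on acidic quench, the amide being more electrophilic than the pyranone carbonyl, which is a vinylogous ester.

Step 5
Reactants: 10 6-[(12Z)-heptadec-12-en-1-yl]-2-methyl-3-(prop-2-enoyl)-4H-pyran-4-one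
Product: 12 (5S)-2-[(12Z)-heptadec-12-en-1-yl]-5-hydroxy-5,6,7,8-tetrahydro-4H-chromen-4-one, via dione 11 (not isolated)
Conditions: DBU (0.2 equiv), THF (0.02 M), 0 °C → rt; then RuCl(p-cymene)[(S,S)-TsDPEN] (2 mol %), HCO2H/Et3N (5:2), 30 °C; neutral work-up
Reagents that add atoms: none
Why: DBU removes a proton from the C8 methyl of 10, which is γ to both the ring carbonyl C4=O and the acryloyl C5=O through C8a=C4a; the delocalised dienolate adds through C8 to the enone β-carbon C7 (equally a 6π-electrocyclisation of the C8=C8a–C4a=C5(O−)–C6=C7 trienolate), protonation at C6 gives dione 11, and its C5 ketone is then reduced by the ruthenium hydride formed from formate through the concerted outer-sphere H−/H+ transfer of Noyori asymmetric transfer hydrogenation. The closest known reaction types are the vinylogous Michael addition of lateral anions of 2-methyl-γ-pyranones and 2-methylchromones and the transfer hydrogenation of 1-tetralone and 4-chromanone with this catalyst. Ring B closes in 6-endo-trig mode at the acceptor (6-enolendo at the donor), forming C7–C8. The only stereocentre, C5, is set by the catalyst: the (S,S)-TsDPEN ligand is expected to deliver hydride to the face that gives the (S)-carbinol, with the planar pyranone taking the place of the arene of 1-tetralone in the CH/π contact with the cymene ligand; the sense of induction would be checked and the (R,R)-ligand used if it proved opposite. The step needs C8 to react rather than the side-chain CH2 on C2 (only C8 is doubly activated and within reach of C7), ring closure to outrun intermolecular addition (high dilution, fresh enone), and hydride to go to C5=O alone (C4=O is a vinylogous ester, the Z-alkene is inert to this catalyst, and the hydride source is added only after the enone is consumed).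

**Compound list**
1 | (11Z)-hexadec-11-en-1-ol | CCCC/C=C\CCCCCCCCCCO | starting material
2 | (11Z)-1-iodohexadec-11-ene | CCCC/C=C\CCCCCCCCCCI | intermediate
3 | tert-butyl acetoacetate | CC(=O)CC(=O)OC(C)(C)C | starting material
4 | tert-butyl (15Z)-3-oxoicos-15-enoate | CCCC/C=C\CCCCCCCCCCCC(=O)CC(=O)OC(C)(C)C | intermediate
5 | N-methoxy-N-methyl-3-oxobutanamide | CC(=O)CC(=O)N(C)OC | starting material
6 | (15Z)-icosa-1,15-diene-1,3-dione (acylketene, not isolated) | CCCC/C=C\CCCCCCCCCCCC(=O)C=C=O | intermediate
7 | (17Z)-2-acetyl-N-methoxy-N-methyl-3,5-dioxodocos-17-enamide (not isolated) | CCCC/C=C\CCCCCCCCCCCC(=O)CC(=O)C(C(C)=O)C(=O)N(C)OC | intermediate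
8 | 6-[(12Z)-heptadec-12-en-1-yl]-N-methoxy-N,2-dimethyl-4-oxo-4H-pyran-3-carboxamide | CCCC/C=C\CCCCCCCCCCCc1cc(=O)c(C(=O)N(C)OC)c(C)o1 | intermediate
9 | vinylmagnesium bromide | C=C[Mg]Br | starting material
10 | 6-[(12Z)-heptadec-12-en-1-yl]-2-methyl-3-(prop-2-enoyl)-4H-pyran-4-one | CCCC/C=C\CCCCCCCCCCCc1cc(=O)c(C(=O)C=C)c(C)o1 | intermediate
11 | 2-[(12Z)-heptadec-12-en-1-yl]-7,8-dihydro-4H-chromene-4,5(6H)-dione (not isolated) | CCCC/C=C\CCCCCCCCCCCc1cc(=O)c2c(o1)CCCC2=O | intermediate
12 | (5S)-2-[(12Z)-heptadec-12-en-1-yl]-5-hydroxy-5,6,7,8-tetrahydro-4H-chromen-4-one | CCCC/C=C\CCCCCCCCCCCc1cc(=O)c2c(o1)CCC[C@@H]2O | target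

Total step count: 5. Longest linear sequence: 5 steps (1 → 2 → 4 → 8 → 10 → 12).

**Steps most likely to fail**

Step 3. Self-condensation of the acylketene, O-acylation that does not move on to carbon, or ring closure onto the amide carbonyl may outrun the wanted C-acylation and cyclodehydration, because the keto amide is a weak carbon nucleophile. The fallback sets out from 4 and 5 and comes back at 8. Compound 5 would first be condensed with pyrrolidine (toluene, removal of water) to (E)-N-methoxy-N-methyl-3-(pyrrolidin-1-yl)but-2-enamide F1, a much stronger carbon nucleophile. Thermolysis of 4 in its presence (toluene, 110 °C) should give, by hetero-Diels–Alder addition of acylketene 6 across the enamine double bond, 6-[(12Z)-heptadec-12-en-1-yl]-N-methoxy-N,2-dimethyl-4-oxo-2-(pyrrolidin-1-yl)-3,4-dihydro-2H-pyran-3-carboxamide F2. Its amine sits on the carbon that becomes C8a, so loss of pyrrolidine (AcOH) can only lead to 8. Because the freed pyrrolidine captures acylketene, 4 would be used in about twofold amount.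

Step 4. The Grignard reagent may add to the pyranone carbonyl or deprotonate the C8 methyl instead of attacking the hindered amide, and the liberated enone may polymerise or capture the released hydroxylamine during work-up. The fallback sets out from 8 and comes back at 10. Reduction with i-Bu2AlH (THF, −78 °C) should give 6-[(12Z)-heptadec-12-en-1-yl]-2-methyl-4-oxo-4H-pyran-3-carbaldehyde F3. Its aldehyde is far more electrophilic than any other site and should take up vinylmagnesium bromide at −78 °C to give racemic 6-[(12Z)-heptadec-12-en-1-yl]-3-(1-hydroxyprop-2-en-1-yl)-2-methyl-4H-pyran-4-one F4. Oxidation with MnO2 (CH2Cl2, rt) would then deliver 10 under neutral conditions for direct use in step 5.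

Step 5. Intermolecular Michael oligomerisation of the enone may compete with ring closure, and hydride transfer to the vinylogous-ester-like C5 ketone of the dione may be slow or poorly face-selective. The fallback sets out from 10 and comes back at 12, setting C5 before ring B is closed. Addition of HCl (dioxane, 0 °C) to the enone should give 3-(3-chloropropanoyl)-6-[(12Z)-heptadec-12-en-1-yl]-2-methyl-4H-pyran-4-one F5, a masked enone that cannot polymerise. Transfer hydrogenation of this open-chain ketone with the same catalyst (β-chloroethyl aryl ketones are standard substrates) should give 3-[(1S)-3-chloro-1-hydroxypropyl]-6-[(12Z)-heptadec-12-en-1-yl]-2-methyl-4H-pyran-4-one F6. LiN(SiMe3)2 (2.2 equiv, THF, −78 → 0 °C) would then form the alkoxide and the C8 carbanion, which displaces chloride at C7 in a 6-exo-tet lateral alkylation to give 12 with C5 untouched.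

**Further compounds**
F1 | step 3 | (E)-N-methoxy-N-methyl-3-(pyrrolidin-1-yl)but-2-enamide | C/C(=C\C(=O)N(C)OC)N1CCCC1
F2 | step 3 | 6-[(12Z)-heptadec-12-en-1-yl]-N-methoxy-N,2-dimethyl-4-oxo-2-(pyrrolidin-1-yl)-3,4-dihydro-2H-pyran-3-carboxamide | CCCC/C=C\CCCCCCCCCCCC1=CC(=O)C(C(=O)N(C)OC)C(C)(N2CCCC2)O1
F3 | step 4 | 6-[(12Z)-heptadec-12-en-1-yl]-2-methyl-4-oxo-4H-pyran-3-carbaldehyde | CCCC/C=C\CCCCCCCCCCCc1cc(=O)c(C=O)c(C)o1
F4 | step 4 | racemic 6-[(12Z)-heptadec-12-en-1-yl]-3-(1-hydroxyprop-2-en-1-yl)-2-methyl-4H-pyran-4-one | CCCC/C=C\CCCCCCCCCCCc1cc(=O)c(C(O)C=C)c(C)o1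
F5 | step 5 | 3-(3-chloropropanoyl)-6-[(12Z)-heptadec-12-en-1-yl]-2-methyl-4H-pyran-4-one | CCCC/C=C\CCCCCCCCCCCc1cc(=O)c(C(=O)CCCl)c(C)o1
F6 | step 5 | 3-[(1S)-3-chloro-1-hydroxypropyl]-6-[(12Z)-heptadec-12-en-1-yl]-2-methyl-4H-pyran-4-one | CCCC/C=C\CCCCCCCCCCCc1cc(=O)c([C@@H](O)CCCl)c(C)o1
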